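Readings and results stem from a simulated flask on assumed constants, noise included.

The spring run, at 2.5 mM of acid, keeps 60.2% of its substrate at 2.50 min. We count turnovers n = k·t, the e-foldings of substrate, with k a pseudo-first-order constant at fixed acid.

- spring: substrate 0.050 M; acid 2.5 mM; run made earlier
- flask: substrate 0.050 M; acid 5.00 mM; time 12 min

spring run (percent of the substrate charged)

| time / min | substrate / % | target / % |
|---|---|---|
| 0.500 | 90.4 | 5.9 |
| 1.00 | 82.0 | 11.0 |
| 1.33 | 75.6 | 12.6 |
| 2.00 | 66.4 | 18.8 |
| 2.50 | 60.2 | 22.4 |

(scatter of a reading: 0.5 percentage points)

- acid is the free proton; pH is minus the decimal logarithm of its molar concentration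
- percentages count the substrate that a species holds: one homo dimer or side product counts as two
- target is meant together with its crystals
- solid, in amounts per volume of the solution: crystals
- the analysis behind the earlier runs scatters by 0.5 percentage points, standard deviation
- steps thought possible: substrate + acid -> weak acid + acid + target; weak acid <-> conjugate base + acid; substrate -> weak acid + target; crystals <-> target; 2 substrate -> homo dimer; substrate + target -> side product

- part of the substrate that has reacted at 12 min
- pH of the solution at 12 min

1. From the last reading of the spring run we read k_s = ln(charged/left)/t = 0.203 min⁻¹.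

2. Of the substrate consumed by then, target holds a share f = 56.3%, so the target channel carries f·k_s = 0.114 min⁻¹.

3. Suppose that whole channel goes in proportion to acid. This flask has twice the acid, so on that supposition k_f = k_s(1 + f) = 0.317 min⁻¹, and the estimate leaves 2.23% of the substrate at 12 min.

4. That supposition is the weak link: one of the steps thought possible forms target without acid, and the spring run holds a single acid level. We therefore credit acid with half of the channel, which gives the turnover rate k_m, the turnovers per minute expected in this flask: 0.260 min⁻¹.

5. So n = 3.12 at 12 min, and we commit to 95.6% reacted. Acid is returned by the step that uses it, so we take pH 2.3 from the 5.00 mM charged.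

The forecast commits to 95% and pH 2.28, slightly less conversion than ours, and says “I lean towards catalysis”.

The flask gives 93.5% reacted and pH 2.30.

    substrate + acid → weak acid + acid + target (k = 25.0 M⁻¹ min⁻¹)
    weak acid ⇌ conjugate base + acid, settled at all times (K = 4.00 × 10⁻⁶ M)
    substrate → weak acid + target (k = 0.0570 min⁻¹)
    crystals ⇌ target, rate k4*(cs4 - [target]) while solid is left; crystals form when [target] > cs4 (solubility = 49.0 mM, k = 3.60 min⁻¹)
    2 substrate → homo dimer (k = 1.00 M⁻¹ min⁻¹)
    substrate + target → side product (k = 0.550 M⁻¹ min⁻¹)

In this flask, just after the start, the step with acid uses substrate 2.2 times as fast as the step without it. The 6.5% left in this flask is 2.73 turnovers at 12 min, fewer than the 3.12 from k_m. For the neighbour read at 3.0 min, k_m gives 45.8% of the substrate left, and that flask holds 46%.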